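0.0151 M/min on Friday's run and 0.0172 M/min on Tuesday's: you asked for a quick number, and we start from these molar slopes of D over the last readings, though the charges differ by a factor of 2.31.

| flask | L | temperature | remark | time |
|---|---|---|---|---|
| Friday's | 0.13 M | 29 °C | run made earlier |  |
| Tuesday's | 0.30 M | 37 °C | run made earlier |  |
| gamma | 0.20 M | 25 °C |  | 4.0 min |
| theta | 0.20 M | 40 °C |  | 1.0 min |

Friday's run (percent of the L charged)

| time / min | D / % |
|---|---|
| 0.333 | 0 |
| 0.500 | 2.1 |
| 0.667 | 4.2 |
| 1.00 | 4.0 |
| 1.50 | 9.2 |
| 2.50 | 20.6 |
| 4.00 | 38.2 |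

Tuesday's run (percent of the L charged)

| time / s | D / % |
|---|---|
| 10.0 | 0.1 |
| 20.0 | 1.5 |
| 30.0 | 1.7 |
| 50.0 | 3.6 |
| 80.0 | 7.1 |
| 90.0 | 6.6 |
| 120 | 10.3 |

(readings scatter by 1 percentage point)

- solid, in amounts per volume of the solution: L
- on the list of suspects stand: Z -> D; Z <-> J; J <-> G; G <-> Z; L <-> Z
- at the start none of L is in solution
- what has only dissolved of L counts as not reacted

* which one finishes higher in amount of D, in percent of the L charged ("neither" within 2 percentage points) (gamma / theta / neither)
* amount of D at the end, in percent of the L charged, gamma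
* amount of D at the end, in percent of the L charged, theta

Call that slope the feed rate: D made per minute on the stretch that reads as straight, in the usual term an apparent zero-order stretch, and like the lag below it is a reading with its scatter. Running each line back to zero D gives a lag of 0.707 min on Friday's run and 0.206 min on Tuesday's, both readings with their scatter. Temperature and charge move together in these runs, so we treat the change as one of temperature, linear for the feed rate and geometric for the lag. Gamma gets 0.0140 M/min after 1.31 min; theta gets a feed rate of 0.0180 M/min after 0.130 min.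

Feed rate times (time minus lag), divided by the [L] charged, gives us 18.9% for gamma and 7.84% for theta. Your forecast says 20.5% and 7%, with gamma ahead: “Gamma finishes higher, mainly because it runs longer.” We stand 1.6 percentage points below you on gamma and 0.84 points above you on theta.

The simulation puts gamma ahead, 18.9% against 7.21% for theta.

    Z → D (k = 0.00550 /s, Ea = 84.0 kJ/mol)
    Z ⇌ J (K = 1.17, k = 0.00466 /s, Ea = 86.0 kJ/mol, ΔH = −15.0 kJ/mol)
    J ⇌ G (K = 0.175, k = 0.00159 /s, Ea = 82.0 kJ/mol, ΔH = −11.0 kJ/mol)
    G ⇌ Z (k = 0.0103 /s, Ea = 91.0 kJ/mol)
    L ⇌ Z, rate k5*(cs5 - [Z]) while solid is left; crystals form when [Z] > cs5 (solubility = 0.0860 M, k = 0.00770 /s)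
    (constants at 25 °C)

That order goes at ten times the time: at 40.0 min gamma holds 98.2% and at 10.0 min theta holds 98.6%, a gap smaller than the margin of 2 points. In theta, D rises from 2.48% at 0.500 min to 7.21% at 1.00 min, which is 0.0189 M/min against our feed rate of 0.0180 M/min. Read theta at 15 s instead: the same feed rate after the same lag gives 1.08%, and that flask holds 0.774% of D.

(The runs were generated by integration with made-up constants, and the scatter is random.)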